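Remark on the chemistry: compounds 1, 2 and 7 are taken as catalogue chemicals, and 2 is racemic, so every chiral intermediate is racemic or a mixture of diastereomers; this has no consequence, because all stereocentres are gone before the achiral target is reached.

## Structural features

The target is an achiral diarylmethane: two brominated catechol rings joined through one CH2 group, with no stereocentre and therefore no adjacent stereocentres to relate. Ring A (A1 bears the CH2) carries bromine at A2 and A5, hydroxyl at A3 and A4, and the only aromatic hydrogen of the molecule at A6. Ring B is hexasubstituted: CH2 at B1, bromine at B2, B5 and B6, hydroxyl at B3 and B4. The fragile elements are three: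

- the free bromocatechols, which are oxidized to ortho-quinones by air in base and by excess halogen;
- the five aryl C–Br bonds, which exclude hydrogenation catalysts, dissolving metals and alkyllithium reagents late in the route;
- the doubly benzylic CH2, which lies para to a hydroxyl on each ring (A4 and B4) and can be oxidized towards a quinone methide.

The real difficulty is placement of substituents, not bond construction. The rings differ only in that B6 carries bromine where A6 carries hydrogen, so bromination of a bis-catechol precursor would not stop short of A6. The key step exploits the contiguous array B2–B3–B4–B5. The oxygen-bearing carbons B3 and B4 are read as an oxalyl unit, and B2 and B5 as the alpha carbons of a hexanedioate branched at the future B1. The ester carbons then mark exactly the two positions next to the hydroxyls for later exchange against bromine.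

## Logic of the disconnections

**13 to 12.** The two O–CH3 bonds on ring A are added in the retrosynthetic sense. The reason is that ring A must be less nucleophilic than ring B while bromine is present and must carry no acidic hydroxyl during the alkoxide-mediated ring construction. The gain is chemoselectivity, not a simpler skeleton. The forward step must cleave two hindered aryl methyl ethers without touching five C–Br bonds or the CH2 bridge.

**12 to 11.** The three C–Br bonds of ring B are cut: B2 and B5 are replaced by carboxyl groups and B6 by hydrogen. A carboxyl ortho to a phenol is replaceable by bromine through ipso attack, so the two bromines flanking the hydroxyls need no directing-group argument. Ring B is reduced to a dihydroxy diacid that maps onto a diester. The forward step must deliver exactly three substitutions on ring B, none at A6, and must not oxidize the catechol.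

**11 to 10.** The two carboxyl groups are returned to methyl esters. The acid is what ipso substitution needs, and the ester is what a condensation delivers. The forward hydrolysis must run with exclusion of air.

**10 to 9.** Two hydrogens are added at B1 and B6. The dihydro compound is the bis-enol of a cyclic bis(beta-keto ester), which is a Claisen retron. The aromatic ring becomes an aliphatic ring with two 1,3-dioxygen relationships. The forward oxidant must remove one molecule of hydrogen without attacking the catechol product or the CH2 bridge.

**9 to 6 and 7.** The bonds B2–B3 and B4–B5 are cut. Each joins the alpha carbon of an ester to a carbonyl carbon, and the two carbonyl carbons are adjacent, so they belong to an oxalate. Ring B disappears, leaving 7 and the open-chain 1,6-diester 6. The forward step must make two acylations in sequence and must favour the crossed reaction over self-condensation of 6.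

**6 to 5.** The two ester carbons are reconnected as a ring double bond. A 1,6-dicarbonyl compound is the cleavage product of a cyclohexene, and the unsymmetrical branch of 6 becomes the single substituent of a 4-substituted cyclohexene. The forward cleavage must bring both termini to the ester level and spare the oxygenated arene.

**5 to 4.** A hydroxyl is added at the benzylic carbon, which exposes a carbonyl-addition retron. The forward step must remove a benzylic hydroxyl without moving or reducing the ring double bond and without touching C–Br.

**4 to 1 and 2 (through 3).** The bond between A1 and the benzylic carbon is cut. The two ring hydrogens of 1 are equivalent and each is ortho to bromine, so deprotonation can give only 3, and 2 already contains the six carbons of ring B minus the oxalyl unit. The forward step needs metalation without bromine–metal exchange or aryne formation, and addition to 2 faster than its enolization.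

## Other disconnections considered

**Alternative 1:** The cut is at A2–Br and A5–Br, taking ring A back to the 4-substituted cyclohexane-1,2-dione A2, which already carries the complete ring B as its dimethyl ether. In the forward key step A2 would take up three equivalents of Br2 at its alpha carbons and lose HBr to give the dibromocatechol A1; demethylation of ring B would finish the synthesis.

- In its favour: both ring-A bromines enter at carbons alpha to a carbonyl, so their positions are fixed by the dione and not by directing effects; no ring has to be closed; no carbon is discarded.
- Against it here: A1 is a free catechol whose A6–H lies para to the A3 hydroxyl, so the halogenation has to stop after exactly three equivalents on the ring that must keep one hydrogen. The hexasubstituted ring-B benzyl unit of A2 has to be assembled first, and its regiocontrolled preparation is a problem of its own.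
- Comparison on structure: the chosen plan puts the exhaustive bromination on ring B, where every position is to be filled, and keeps ring A as a deactivated diether. It is the better of the two on the A6 question.
- Comparison on mechanism: both plans are equal in letting carbonyl chemistry, not aromatic directing effects, decide where bromine goes.
- Comparison on step economy: Alternative 1 is the better after its key step (two steps against four after 9) and the better on atom economy, since the chosen plan loses two ester carbons as CO2.

**Alternative 2:** The cut is at A1–A2 and A5–A6. Ring A would be made by cycloaddition of the thiophene dioxide A4 (diene) to the terminal alkyne of the propargyl arene A5, followed by cheletropic loss of SO2, to give the tetramethyl ether A3; fourfold demethylation would follow.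

- In its favour: the plan is convergent; the diene is symmetric, so there is no regiochemical question; ring A arrives with both bromines, both oxygens and A6–H in place, so no bromination is needed once the rings are joined. On the A6 question this is better than the chosen plan, which relies on a reactivity difference between the rings in step 7.
- Against it here: a thiophene dioxide reacts as an electron-poor diene, and the two methoxy groups of A4 raise its acceptor orbital, while an unactivated terminal alkyne is a weak partner. The temperatures this may require invite dimerization of A4 and propargyl-to-allene isomerization of A5. Oxidation at sulfur of an electron-rich thiophene to reach A4 is itself uncertain. The hexasubstituted ring B in A5 is only moved to another fragment, not solved.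
- Comparison: Alternative 2 is the equal or the better in convergence and possibly in the longest linear sequence, if A4 and A5 can be had. The chosen plan rests on a condensation with close precedent, and its mechanism is reversible and thermodynamically driven, where the cycloaddition depends on an unfavourable electronic pairing.

**Alternative 3:** The cut is at B3–B4. The 3-substituted hexanedial A7 would be treated with samarium diiodide SmI2 (divalent samarium); the two ketyl radicals would couple and close ring B as the cis-diol A6. Oxidation to the dione A8, bromination with aromatization, bromination at B6 and demethylation would follow.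

- In its favour: A7 would come from compound 5 by reductive ozonolysis; pinacol closure of 1,6-dialdehydes to cis-cyclohexane-1,2-diols is reliable and proceeds under neutral conditions; no self-condensation competes; no carbon is added only to be removed.
- Against it here: the ring that is closed is the ring that was just opened. A6 has the constitution of the cis-dihydroxylation product of 5, so the open-and-close detour buys nothing. A6 is three oxidation levels below a catechol. The bromines at B2 and B5 would then enter through enol bromination of A8 with at least four equivalents of Br2 and the HBr that goes with them, a longer exposure of ring A than in the chosen plan. Stoichiometric divalent samarium must also leave the two aryl bromides alone, which requires working without strongly activating additives.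
- Comparison on structure: both plans build the same ring from the same carbons of 5, and the stereochemistry of A6 is irrelevant in the same way that the stereocentre of 9 is.
- Comparison on step economy: Alternative 3 is the equal or slightly the better (three steps after A6 against four after 9).
- Comparison on mechanism: the chosen plan reaches the dihydroaromatic oxidation level directly and labels B2 and B5 with carboxyl groups, so that the final halogenation is a defined substitution and not an oxidation–halogenation cascade.

Key step: step 4

## Route

Step 1
Reactants: 1 1,4-dibromo-2,3-dimethoxybenzene; 2 cyclohex-3-ene-1-carbaldehyde (racemic)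
Product: 4 (2,5-dibromo-3,4-dimethoxyphenyl)(cyclohex-3-en-1-yl)methanol (both racemic diastereomers), via (2,5-dibromo-3,4-dimethoxyphenyl)magnesium chloride 3 (not isolated)
Conditions: TMPMgCl·LiCl (1.2 equiv), THF, 0 °C to rt; then 2 (1.3 equiv), −20 °C to rt; 1 M HCl, 0 °C
Reagents that add atoms: none
Why: The two ring hydrogens of 1 are equivalent and each lies ortho to bromine, so directed deprotonation by the hindered magnesium amide can give only 3, whose covalent C–Mg bond should resist loss of MgBrCl (aryne formation) and bromine migration at this temperature. Grignard-type 1,2-addition of 3 to the aldehyde 2 forms the bond from A1 to the future CH2; the carbinol centre forms without control, which does not matter because step 2 removes it.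

Step 2
Reactants: 4 (2,5-dibromo-3,4-dimethoxyphenyl)(cyclohex-3-en-1-yl)methanol
Product: 5 1,4-dibromo-5-(cyclohex-3-en-1-ylmethyl)-2,3-dimethoxybenzene (racemic)
Conditions: Et3SiH (3 equiv), CF3CO2H (10 equiv), CH2Cl2, 0 °C to rt
Reagents that add atoms: none
Why: Ionic hydrogenation of a benzylic alcohol: acid ionizes the carbinol to a benzylic cation that the para methoxy group at A4 helps to stabilize, and triethylsilane transfers hydride to it. An isolated 1,2-disubstituted alkene is not reduced by this reagent pair because it would have to pass through a secondary cation, and excess silane at low temperature keeps the benzylic cation short-lived.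

Step 3
Reactants: 5 1,4-dibromo-5-(cyclohex-3-en-1-ylmethyl)-2,3-dimethoxybenzene
Product: 6 dimethyl 3-[(2,5-dibromo-3,4-dimethoxyphenyl)methyl]hexanedioate (racemic)
Conditions: O3, 2.5 M NaOH in MeOH (5 equiv), CH2Cl2, −78 °C; then H2O, rt
Reagents that add atoms: ozone, [O-][O+]=O; methanol, CO
Why: Ozonolysis in methanolic NaOH takes each CH= terminus of the ring double bond directly to a methyl ester, the peroxidic terminus by base-induced loss of water after capture by methanol and the aldehyde terminus by ozone oxidation of its hemiacetal anion. The brominated arene is far less reactive towards ozone than the alkene at −78 °C, and cleavage of the 4-substituted cyclohexene places the branch at C3 of the hexanedioate.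

Step 4
Reactants: 6 dimethyl 3-[(2,5-dibromo-3,4-dimethoxyphenyl)methyl]hexanedioate; 7 dimethyl oxalate
Product: 9 dimethyl 5-[(2,5-dibromo-3,4-dimethoxyphenyl)methyl]-2,3-dihydroxycyclohexa-1,3-diene-1,4-dicarboxylate (racemic), via oxalyl triester 8 (not isolated)
Conditions: NaOMe (2.5 equiv), 7 (1.5 equiv), toluene–MeOH, slow addition of 6 at rt, then 70 °C with MeOH distilled off; 1 M HCl, 0 °C
Reagents that add atoms: none
Why: Methoxide reversibly deprotonates 6 at the alpha CH2 remote from the branch (the future B5), and this enolate adds to 7, which cannot enolize and is the most electrophilic ester in the flask; loss of methoxide forms B4–B5 and gives 8 as its stabilized enolate. A second deprotonation at the alpha CH2 next to the branch (the future B2) gives an enolate that attacks the remaining oxalyl ester carbonyl and expels methoxide, forming B2–B3; if the two acylations occur in the other order the same ring results. The closest known reaction is the double Claisen condensation of dialkyl hexanedioates with dialkyl oxalates to 2,3-dioxocyclohexane-1,4-dicarboxylates, whose second stage is a Dieckmann-type closure. Ring B closes in the 6-exo-trig mode (enolexo), the attacked ester C=O lying outside the ring being formed. No stereocentre is created, since both alpha carbons end as enol carbons, and the existing centre at C5 of 9 is racemic and is lost in step 5. The selectivity required is crossed acylation ahead of Dieckmann closure of 6 to a cyclopentanone: slow addition of 6 to base and excess 7 keeps each enolate facing oxalate, and all Claisen steps are reversible under methoxide whereas the doubly deprotonated bis-enolate of 9 is the thermodynamic sink, which removal of methanol deepens. Methyl esters with methoxide exclude ester scrambling, and acidification liberates 9 as the hydrogen-bonded bis-enol.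

Step 5
Reactants: 9 dimethyl 5-[(2,5-dibromo-3,4-dimethoxyphenyl)methyl]-2,3-dihydroxycyclohexa-1,3-diene-1,4-dicarboxylate
Product: 10 dimethyl 5-[(2,5-dibromo-3,4-dimethoxyphenyl)methyl]-2,3-dihydroxybenzene-1,4-dicarboxylate
Conditions: DDQ (1.05 equiv), 1,4-dioxane, rt to 50 °C
Reagents that add atoms: none
Why: Quinone dehydrogenation: DDQ abstracts hydride from a ring C–H of the cyclohexadiene and the cation loses a proton, driven by the gain of aromaticity. The catechol diester formed is electron-poor and much harder to oxidize than 9, so one equivalent should stop at 10.

Step 6
Reactants: 10 dimethyl 5-[(2,5-dibromo-3,4-dimethoxyphenyl)methyl]-2,3-dihydroxybenzene-1,4-dicarboxylate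
Product: 11 5-[(2,5-dibromo-3,4-dimethoxyphenyl)methyl]-2,3-dihydroxybenzene-1,4-dicarboxylic acid
Conditions: NaOH (6 equiv), MeOH–H2O, reflux, N2; then HCl to pH 1
Reagents that add atoms: sodium hydroxide, [Na+].[OH-]
Why: Saponification of both methyl esters by acyl–oxygen cleavage; the neighbouring phenoxides slow the attack but refluxing aqueous base should suffice, and oxygen is excluded because catecholates autoxidize. Aryl bromides and aryl methyl ethers are inert to these conditions.

Step 7
Reactants: 11 5-[(2,5-dibromo-3,4-dimethoxyphenyl)methyl]-2,3-dihydroxybenzene-1,4-dicarboxylic acid
Product: 12 3,4,6-tribromo-5-[(2,5-dibromo-3,4-dimethoxyphenyl)methyl]benzene-1,2-diol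
Conditions: Br2 (3.1 equiv), AcOH–H2O, 0 °C to rt, dark; aq NaHSO3
Reagents that add atoms: bromine, BrBr
Why: Electrophilic bromination at B6 (para to the B3 hydroxyl) and double ipso-bromodecarboxylation at B2 and B5, each of which is ortho to a phenolic hydroxyl: attack at the carboxyl-bearing carbon gives a cyclohexadienone acid that loses CO2 to rearomatize, as in the bromodecarboxylation of salicylic acids. Ring A should keep A6–H because it carries two bromines and two methoxy groups that are each twisted out of conjugation by two ortho neighbours, so it is far less reactive than the free catechol; darkness suppresses radical attack on the CH2, and the bisulfite work-up returns any ortho-quinone to the catechol.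

Step 8
Reactants: 12 3,4,6-tribromo-5-[(2,5-dibromo-3,4-dimethoxyphenyl)methyl]benzene-1,2-diol
Product: 13 3,4,6-tribromo-5-[(2,5-dibromo-3,4-dihydroxyphenyl)methyl]benzene-1,2-diol (the target)
Conditions: BBr3 (6 equiv), CH2Cl2, −78 °C to rt; then H2O, 0 °C
Reagents that add atoms: none
Why: Lewis-acid ether cleavage: each methoxy oxygen coordinates boron and bromide removes the methyl group by SN2 attack, and hydrolysis of the aryl borates frees the phenols. Aryl C–Br bonds and the CH2 bridge do not react, and the excess covers the reagent consumed by the two free hydroxyls of ring B.

## Compound list

1 | 1,4-dibromo-2,3-dimethoxybenzene | COc1c(Br)ccc(Br)c1OC | starting material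
2 | cyclohex-3-ene-1-carbaldehyde (racemic) | O=CC1CCC=CC1 | starting material
3 | (2,5-dibromo-3,4-dimethoxyphenyl)magnesium chloride, LiCl complex (not isolated) | Cl[Mg]c1cc(Br)c(OC)c(OC)c1Br | intermediate
4 | (2,5-dibromo-3,4-dimethoxyphenyl)(cyclohex-3-en-1-yl)methanol (both racemic diastereomers) | OC(C1CCC=CC1)c1cc(Br)c(OC)c(OC)c1Br | intermediate
5 | 1,4-dibromo-5-(cyclohex-3-en-1-ylmethyl)-2,3-dimethoxybenzene (racemic) | C1=CCC(Cc2cc(Br)c(OC)c(OC)c2Br)CC1 | intermediate
6 | dimethyl 3-[(2,5-dibromo-3,4-dimethoxyphenyl)methyl]hexanedioate (racemic) | COC(=O)CCC(CC(=O)OC)Cc1cc(Br)c(OC)c(OC)c1Br | intermediate
7 | dimethyl oxalate | COC(=O)C(=O)OC | starting material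
8 | dimethyl 4-[(2,5-dibromo-3,4-dimethoxyphenyl)methyl]-2-(2-methoxy-2-oxoacetyl)hexanedioate (diastereomer mixture, present as its sodium enolate, not isolated) | COC(=O)C(=O)C(C(=O)OC)CC(Cc1cc(Br)c(OC)c(OC)c1Br)CC(=O)OC | intermediate
9 | dimethyl 5-[(2,5-dibromo-3,4-dimethoxyphenyl)methyl]-2,3-dihydroxycyclohexa-1,3-diene-1,4-dicarboxylate (racemic) | COC(=O)C1=C(O)C(O)=C(C(=O)OC)C(Cc2cc(Br)c(OC)c(OC)c2Br)C1 | intermediate
10 | dimethyl 5-[(2,5-dibromo-3,4-dimethoxyphenyl)methyl]-2,3-dihydroxybenzene-1,4-dicarboxylate | COC(=O)c1cc(Cc2cc(Br)c(OC)c(OC)c2Br)c(C(=O)OC)c(O)c1O | intermediate
11 | 5-[(2,5-dibromo-3,4-dimethoxyphenyl)methyl]-2,3-dihydroxybenzene-1,4-dicarboxylic acid | OC(=O)c1cc(Cc2cc(Br)c(OC)c(OC)c2Br)c(C(=O)O)c(O)c1O | intermediate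
12 | 3,4,6-tribromo-5-[(2,5-dibromo-3,4-dimethoxyphenyl)methyl]benzene-1,2-diol | COc1c(Br)cc(Cc2c(Br)c(O)c(O)c(Br)c2Br)c(Br)c1OC | intermediate
13 | 3,4,6-tribromo-5-[(2,5-dibromo-3,4-dihydroxyphenyl)methyl]benzene-1,2-diol | Oc1c(Br)cc(Cc2c(Br)c(O)c(O)c(Br)c2Br)c(Br)c1O | target

## Step count and least certain steps

Total step count: 8. Longest linear sequence: 8 steps (from 1 to 13; 2 and 7 enter as purchased reagents).

**Step 4 (key step).** Dieckmann self-condensation of 6 to a five-membered keto ester may outrun the crossed acylation, or the sequence may stall at 8 because enolization at the carbon next to the branch is slow. The fallback replaces equilibrium control by irreversible acylation of a preformed bis-enol equivalent. Setting out from 6, LDA with Me3SiCl present from the start (THF, −78 °C) should trap each ester enolate before it can cyclize and give the bis(silyl ketene acetal) 3-[(2,5-dibromo-3,4-dimethoxyphenyl)methyl]-1,6-dimethoxy-1,6-bis(trimethylsilyloxy)hexa-1,5-diene F1. Oxalyl chloride (CH2Cl2, −78 °C to rt, ZnCl2 as catalyst if needed) should then acylate both ketene acetal carbons in turn, the second time within the molecule, and methanolic work-up comes back to the route at 9.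

**Step 2.** The benzylic cation may rearrange by hydride shift from the ring methine and onward into the allylic position, which would move the double bond; the cation may also be captured by the ring alkene, or the acid may add to the alkene. Each of these would lead to a wrongly branched or saturated ring. The fallback removes the oxygen by a radical path. Setting out from 4, NaH, CS2 and MeI (THF, 0 °C to rt) should give the xanthate O-[(2,5-dibromo-3,4-dimethoxyphenyl)(cyclohex-3-en-1-yl)methyl] S-methyl carbonodithioate F2. Barton–McCombie reduction (Bu3SnH, AIBN, toluene, 80 °C) should then give 5, where the route is rejoined; the thiocarbonyl group captures the stannyl radical much faster than an aryl bromide does.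

**Step 7.** Ipso substitution of the carboxyl groups may be sluggish and call for excess bromine or heat; selectivity would then erode through bromination of ring A at A6, or the catechol would be oxidized to the ortho-quinone. The fallback separates decarboxylation from halogenation. Setting out from 11, thermal protodecarboxylation (quinoline, 190 °C, argon), which salicylic-type acids undergo, should give 4-[(2,5-dibromo-3,4-dimethoxyphenyl)methyl]benzene-1,2-diol F3. Its unencumbered catechol ring should take up three equivalents of Br2 at its three free positions at low temperature (CH2Cl2–AcOH, −20 to 0 °C), returning to the route at 12.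

**Step 1.** Deprotonation next to bromine by the magnesium amide may be slow, and on warming the arylmagnesium may lose MgBrCl to an aryne or scramble its bromine. The fallback makes the carbon–metal bond by exchange. Setting out from 1, electrophilic iodination (N-iodosuccinimide, CF3SO3H, CH2Cl2, 0 °C to rt) at the only type of free position should give 1,4-dibromo-5-iodo-2,3-dimethoxybenzene F4. Iodine–magnesium exchange with iPrMgCl·LiCl (THF, −30 °C), which is much faster at C–I than at C–Br, should then come back to the route at 3, which is carried on to 4 as in step 1.

**Step 3.** One terminus may be oxidized incompletely, leaving an aldehyde ester, or the esters may be partly saponified during work-up. The fallback isolates the diacid. Setting out from 5, ozonolysis (CH2Cl2–MeOH, −78 °C) with oxidative work-up (H2O2, HCO2H, heat) should give 3-[(2,5-dibromo-3,4-dimethoxyphenyl)methyl]hexanedioic acid F5, and Fischer esterification (MeOH, H2SO4 as catalyst, reflux) comes back to the route at 6.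

## Further compounds

F1 | step 4 | 3-[(2,5-dibromo-3,4-dimethoxyphenyl)methyl]-1,6-dimethoxy-1,6-bis(trimethylsilyloxy)hexa-1,5-diene (racemic, mixture of double-bond isomers) | COC(O[Si](C)(C)C)=CC(Cc1cc(Br)c(OC)c(OC)c1Br)CC=C(OC)O[Si](C)(C)C
F2 | step 2 | O-[(2,5-dibromo-3,4-dimethoxyphenyl)(cyclohex-3-en-1-yl)methyl] S-methyl carbonodithioate (diastereomer mixture) | CSC(=S)OC(C1CCC=CC1)c1cc(Br)c(OC)c(OC)c1Br
F3 | step 7 | 4-[(2,5-dibromo-3,4-dimethoxyphenyl)methyl]benzene-1,2-diol | Oc1ccc(Cc2cc(Br)c(OC)c(OC)c2Br)cc1O
F4 | step 1 | 1,4-dibromo-5-iodo-2,3-dimethoxybenzene | COc1c(Br)cc(I)c(Br)c1OC
F5 | step 3 | 3-[(2,5-dibromo-3,4-dimethoxyphenyl)methyl]hexanedioic acid (racemic) | OC(=O)CCC(CC(=O)O)Cc1cc(Br)c(OC)c(OC)c1Br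
A1 | alternative 1 | 3,6-dibromo-4-[(2,5,6-tribromo-3,4-dimethoxyphenyl)methyl]benzene-1,2-diol | Oc1c(Br)cc(Cc2c(Br)c(OC)c(OC)c(Br)c2Br)c(Br)c1O
A2 | alternative 1 | 4-[(2,5,6-tribromo-3,4-dimethoxyphenyl)methyl]cyclohexane-1,2-dione (racemic) | O=C1CCC(Cc2c(Br)c(OC)c(OC)c(Br)c2Br)CC1=O
A3 | alternative 2 | 1,2,4-tribromo-3-[(2,5-dibromo-3,4-dimethoxyphenyl)methyl]-5,6-dimethoxybenzene | COc1c(Br)cc(Cc2c(Br)c(OC)c(OC)c(Br)c2Br)c(Br)c1OC
A4 | alternative 2 | 2,5-dibromo-3,4-dimethoxythiophene 1,1-dioxide | COC1=C(Br)S(=O)(=O)C(Br)=C1OC
A5 | alternative 2 | 1,2,4-tribromo-5,6-dimethoxy-3-(prop-2-yn-1-yl)benzene | C#CCc1c(Br)c(OC)c(OC)c(Br)c1Br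
A6 | alternative 3 | cis-4-[(2,5-dibromo-3,4-dimethoxyphenyl)methyl]cyclohexane-1,2-diol (racemic, either configuration at C4) | O[C@H]1CCC(Cc2cc(Br)c(OC)c(OC)c2Br)C[C@H]1O
A7 | alternative 3 | 3-[(2,5-dibromo-3,4-dimethoxyphenyl)methyl]hexanedial (racemic) | O=CCCC(CC=O)Cc1cc(Br)c(OC)c(OC)c1Br
A8 | alternative 3 | 4-[(2,5-dibromo-3,4-dimethoxyphenyl)methyl]cyclohexane-1,2-dione (racemic) | O=C1CCC(Cc2cc(Br)c(OC)c(OC)c2Br)CC1=O
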